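**Proposed synthesis of (S)-2-(3-hydroxy-4,5-dimethoxyphenyl)-7,8-dimethoxychroman-4-one (20) by a boryl-directed aryne annulation**

## Analysis of the target

The target 20 is a flavanone: an aromatic ring A fused to a dihydropyranone (ring C) that carries aryl ring B at C2. C2 is the only stereocentre and has the S configuration (O1 > C1′ > C3 > H). It is benzylic, bonded to the ring oxygen and β to the C4 carbonyl, so base or strong acid can open ring C by E1cB to the 2′-hydroxychalcone and re-close it, which erases the centre; the same C2–O1 bond is a benzylic ether and is open to hydrogenolysis. Ring A is 1,2,3,4-tetrasubstituted, with O1, the C8 oxygen and the C7 oxygen contiguous and C5/C6 unsubstituted; ring B has one free phenol beside two methyl ethers, and it must stay distinguishable from the C8 oxygen. The difficulty is therefore twofold: C2 must be set in high enantiopurity and kept away from enolising conditions, and the crowded oxygen pattern of ring A must be built without regiochemical ambiguity. The plan rests on the fact that O1 and the C4 acyl carbon sit on neighbouring ring A carbons, C8a and C4a. Ring C is then a 3-hydroxy ester (O1–C2–C3–C4) laid across a 1,2-dehydroarene, with C2 already formed; to steer the oxygen to C8a, C8 is carried as a boronate and turned into the methoxy group afterwards.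

## Retrosynthetic reasoning

**20 ⇒ 19.** The free 3′-hydroxyl is traced back to its benzyl ether 19. Protection is needed because the C8 oxygen arrives late as a free phenol and has to be methylated on its own. Benzyl is chosen because it survives organomagnesium, oxidative and alkylating conditions and comes off under neutral hydrogenolysis.

**19 ⇒ 18 ⇒ 17.** The C8 methoxy group is traced to phenol 18 and that to pinacol boronate 17. No skeletal bond is cut. Boron is placed at C8 because it is the element that controls the regiochemistry of the ring-forming step, and C–B oxidation puts oxygen on the same carbon.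

**17 ⇒ 6 + 13.** Ring C is cut at O1–C8a and C4a–C4, giving iodo triflate 6 (an aryne precursor) and hydroxy ester 13. Cutting O1–C2 instead would require substitution or conjugate addition at the benzylic stereocentre, and cutting C2–C3 would create C2 on an enolisable ring. The chosen cut leaves every bond to C2 untouched, so 13 delivers the stereocentre intact. The forward reaction has to release aryne 15 from 6 in the presence of alkoxide 14, add oxygen at the carbon next to boron, and let the resulting arylmagnesium 16 acylate itself on the ester.

**6 ⇒ 5 ⇒ 4 ⇒ 2 ⇒ 1.** The triflate comes from phenol 5 and that from carbamate 4. The C–B bond of 4 is cut back to a C–H bond of carbamate 2; this hydrogen lies between the carbamate and methoxy oxygens and is the most acidic on the ring. The iodine is bought in with phenol 1, ortho to the hydroxyl and para to the methoxy group. No electrophilic iodination then has to be run beside a boronate, where ipso attack and para attack would compete.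

**13 ⇒ 12 ⇒ 9 + 10; 9 ⇒ 7.** The carbinol is traced to ketone 12, so that C2 is set by enantioselective hydrogenation on an open chain. The C2–C3 bond is cut to acid 9 and malonate half-ester 10 (through imidazolide 11). Acid 9 comes from phenolic acid 7 by benzylation through ester 8.

## Alternatives that were turned down

**Alternative 1: flavone by palladium-catalysed carbonylative coupling, then reduction.**
- Disconnection: ring C is cut at C4a–C4, C4–C3 and O1–C2, giving the iodophenol 6-iodo-2,3-dimethoxyphenol A1, a one-carbon carbonyl source and the ring B alkyne 1-(benzyloxy)-5-ethynyl-2,3-dimethoxybenzene A2.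
- Forward key step: a palladium–phosphine catalyst under a carbonylating atmosphere in a secondary amine would join A1, the carbonyl unit and A2 by carbonylative Sonogashira coupling, and the ynone would close by 6-endo addition of the phenol to give the flavone 2-[3-(benzyloxy)-4,5-dimethoxyphenyl]-7,8-dimethoxy-4H-chromen-4-one A3.
- For: three bonds of ring C form in one flask, each by a well-known event, and ring A arrives from A1 with both methoxy groups in place, so no boron-to-oxygen exchange is needed.
- Against: A3 is planar at C2. The stereocentre would have to be created afterwards by enantioselective conjugate reduction of a β-aryl-β-aryloxy enone, a deactivated vinylogous ester. Its product is more easily reduced at C4 and more easily ring-opened than A3 itself, and 5-exo closure to the aurone competes in the cyclisation.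
- Comparison: this alternative is stronger on precedent and probably shorter to the bicyclic skeleton. The chosen plan offers instead a stereocentre made on an open-chain ketone by a dependable hydrogenation, never generated on the heterocycle.

**Alternative 2: ring A carried as a dihydro ring, asymmetric aldol, aromatisation at the end.**
- Disconnection: C2–C3 and O1–C8a, with ring A at the 5,6-dihydro level, giving the cross-conjugated bis(trimethylsilyl) dienol ether A4 and the ring B aldehyde 3-(benzyloxy)-4,5-dimethoxybenzaldehyde A5.
- Forward key step: a vinylogous Mukaiyama aldol addition of the terminal CH2 of A4 to A5 under a chiral titanium Lewis acid, then acid-induced cyclodehydration, would give tetrahydrochromenone A6; dehydrogenation of C5–C6 and debenzylation would finish.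
- For: C2 is set catalytically in the C–C bond-forming event, and the oxygen pattern of ring A is present from the start. On stereochemical economy this is at least equal to the chosen plan.
- Against: A4 is a hydrolytically labile, doubly silylated enol ether of a non-aromatic ring and needs several steps. The final oxidation of A6 must take two hydrogens from C5–C6 while leaving C2–H and C3–H alone, yet quinones and hot palladium, which aromatise such rings, also turn flavanones into flavones. The stereocentre is thus at risk in the last skeletal step.
- Comparison: the chosen plan keeps ring A aromatic throughout and places its uncertain step in the middle of the route. It gives up catalytic creation of C2 during ring formation and replaces it with a ketone hydrogenation.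

**Alternative 3: ring C closed by copper-mediated aryl ether formation from a 1,3-diol.**
- Disconnection: only O1–C8a is cut, with C4 at the alcohol level, giving (1S,3S)-diol A7 with a bromine at the future C8a.
- Forward key step: a copper–phenanthroline catalyst with a carbonate base would couple the C2 hydroxyl of A7 with the aryl bromide (intramolecular Ullmann-type etherification) to give chromanol A8. The C2–O bond is not touched, so the configuration is retained. Oxidation of A8 at C4 would give 19 and debenzylation 20.
- For: every step is of a known type, the bromine fixes the ring A regiochemistry, only the six-membered closure is possible, and the step count is comparable or lower. On predictability this alternative is stronger than the chosen plan.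
- Against: two carbinol centres must be set in A7 although one is destroyed later. The bromide is flanked by the C8 methoxy group and the side chain, which is unfavourable for coupling with a secondary benzylic alkoxide. Hot carbonate invites dehydration of an electron-rich benzylic alcohol, and an extra oxidation is needed.
- Comparison: the chosen plan offers both ring bonds in one operation directly at the ketone level, no redundant stereocentre, and a convergent union of two short fragments.

Key step: step 8

Remark on the chemistry: 2-iodo-5-methoxyphenol (1), 3-hydroxy-4,5-dimethoxybenzoic acid (7) and potassium monomethyl malonate (10) are taken as purchasable.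

## Route

**Step 1**
Reactants: 1 2-iodo-5-methoxyphenol
Product: 2 2-iodo-5-methoxyphenyl N,N-diethylcarbamate
Conditions: ClCONEt2, K2CO3, MeCN, reflux
Reagents that add atoms: N,N-diethylcarbamoyl chloride, CCN(CC)C(Cl)=O
Why: O-carbamoylation of the phenoxide by nucleophilic acyl substitution; the diethylcarbamate is the strongest oxygen-based director for the coming deprotonation and is inert to LiN(iPr)2 at −78 °C.

**Step 2**
Reactants: 2 2-iodo-5-methoxyphenyl N,N-diethylcarbamate
Product: 4 6-iodo-3-methoxy-2-(4,4,5,5-tetramethyl-1,3,2-dioxaborolan-2-yl)phenyl N,N-diethylcarbamate, via lithium aryl(triisopropoxy)borate 3 (not isolated)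
Conditions: LiN(iPr)2 (LDA), B(OiPr)3, THF, −78 °C; then pinacol, AcOH, rt
Reagents that add atoms: triisopropyl borate, CC(C)OB(OC(C)C)OC(C)C; pinacol, CC(C)(O)C(C)(C)O
Why: Directed ortho-metalation with in situ borate trapping: the C–H between the carbamate and methoxy oxygens is the most acidic, LiN(iPr)2 does not exchange the aryl iodide, and immediate capture by the borate should forestall anionic Fries rearrangement and iodine migration; pinacol then transesterifies the borate.

**Step 3**
Reactants: 4 6-iodo-3-methoxy-2-(4,4,5,5-tetramethyl-1,3,2-dioxaborolan-2-yl)phenyl N,N-diethylcarbamate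
Product: 5 6-iodo-3-methoxy-2-(4,4,5,5-tetramethyl-1,3,2-dioxaborolan-2-yl)phenol
Conditions: Cp2Zr(H)Cl, THF, rt; then H2O
Reagents that add atoms: none
Why: Reductive carbamate cleavage by hydrozirconation of the C=O group and collapse to the aryloxide Cp2Zr(OAr)Cl and a formamide; no hydroxide is involved, so the boronate flanked by two oxygens is not exposed to protodeboronation, and the aryl iodide should not react with Cp2Zr(H)Cl at room temperature.

**Step 4**
Reactants: 5 6-iodo-3-methoxy-2-(4,4,5,5-tetramethyl-1,3,2-dioxaborolan-2-yl)phenol
Product: 6 6-iodo-3-methoxy-2-(4,4,5,5-tetramethyl-1,3,2-dioxaborolan-2-yl)phenyl trifluoromethanesulfonate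
Conditions: Tf2O, Et3N, CH2Cl2, −78 → 0 °C
Reagents that add atoms: trifluoromethanesulfonic anhydride, O=S(=O)(OS(=O)(=O)C(F)(F)F)C(F)(F)F
Why: O-sulfonylation of the phenol; the pinacol boronate and the aryl iodide are inert to the anhydride and the amine base at low temperature.

**Step 5**
Reactants: 7 3-hydroxy-4,5-dimethoxybenzoic acid
Product: 9 3-(benzyloxy)-4,5-dimethoxybenzoic acid, via benzyl 3-(benzyloxy)-4,5-dimethoxybenzoate 8 (not isolated)
Conditions: BnBr, K2CO3, acetone, reflux; concentrate; NaOH, MeOH/H2O, reflux; HCl
Reagents that add atoms: benzyl bromide, BrCc1ccccc1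
Why: Williamson alkylation of phenoxide and carboxylate, then saponification of the benzyl ester only; the aryl benzyl ether is stable to hydroxide.

**Step 6**
Reactants: 9 3-(benzyloxy)-4,5-dimethoxybenzoic acid; 10 potassium monomethyl malonate
Product: 12 methyl 3-[3-(benzyloxy)-4,5-dimethoxyphenyl]-3-oxopropanoate, via acyl imidazolide 11 (not isolated)
Conditions: CDI, THF, rt; then 10, MgCl2, Et3N, MeCN, rt → 45 °C; aq. HCl
Reagents that add atoms: none
Why: Masamune–Brooks homologation: the magnesium enolate of the malonate half-ester is C-acylated by the imidazolide and loses CO2, giving the β-keto ester under nearly neutral conditions.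

**Step 7**
Reactants: 12 methyl 3-[3-(benzyloxy)-4,5-dimethoxyphenyl]-3-oxopropanoate
Product: 13 methyl (S)-3-[3-(benzyloxy)-4,5-dimethoxyphenyl]-3-hydroxypropanoate
Conditions: H2 (50 bar), RuCl2[(R)-BINAP] (1 mol%), MeOH, 50 °C
Reagents that add atoms: none
Why: Noyori asymmetric hydrogenation of a β-keto ester: chelation of ketone and ester to divalent ruthenium fixes the face, and the (R)-ligand should deliver hydride to give the S carbinol (S because aryl outranks CH2CO2Me); the benzyl ether is not hydrogenolysed by this catalyst and methanol matches the methyl ester.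

**Step 8**
Reactants: 6 6-iodo-3-methoxy-2-(4,4,5,5-tetramethyl-1,3,2-dioxaborolan-2-yl)phenyl trifluoromethanesulfonate; 13 methyl (S)-3-[3-(benzyloxy)-4,5-dimethoxyphenyl]-3-hydroxypropanoate
Product: 17 (S)-2-[3-(benzyloxy)-4,5-dimethoxyphenyl]-7-methoxy-8-(4,4,5,5-tetramethyl-1,3,2-dioxaborolan-2-yl)chroman-4-one, via chloromagnesium alkoxide 14 (not isolated), via 3-boryl-4-methoxybenzyne 15 (not isolated), via arylmagnesium ether 16 (not isolated)
Conditions: 13, iPrMgCl·LiCl (1.0 equiv), THF, −78 °C; then 6; then iPrMgCl·LiCl (1.1 equiv), −78 → −40 °C; aq. NH4Cl, −40 °C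
Reagents that add atoms: none
Why: Proposed new method: the first equivalent of iPrMgCl·LiCl turns 13 into chloromagnesium alkoxide 14, and the second undergoes iodine–magnesium exchange with 6 at −78 °C, after which loss of the ortho triflate releases aryne 15. Alkoxide 14 adds to the aryne carbon next to boron (the future C8a), forming O1–C8a and leaving the carbanion as arylmagnesium 16 at the remote carbon (the future C4a). That carbon–magnesium bond then attacks the tethered methyl ester in a 6-exo-trig acyl substitution, forming C4a–C4, expelling the alkoxy group and closing ring C. The closest known reaction types are the annulation of arynes with salicylate esters to xanthones (O-addition followed by intramolecular acylation) and the proximal-selective addition of amines to 3-borylarynes released from borylated iodoaryl triflates by the same Grignard reagent; an aliphatic β-hydroxy ester has not been used in this way. The step needs regioselective O-addition at C8a: the electropositive, σ-donating boryl group polarises the aryne so that the nucleophile enters at the adjacent carbon and negative charge builds up at the distal one, coordination of the alkoxide to boron would reinforce this, and the C7 methoxy group is one position further away and should have little say, whereas an oxygen substituent at C8 would direct the other way, which is why C8 is carried as boron here. No stereocentre is created: C2 comes from 13 and none of its bonds is made or broken, so its integrity depends only on suppressing retro-aldol cleavage of 14 and base-induced opening of 17, which the low temperature, the covalent magnesium counter-ion and the cold quench are meant to secure. Chemoselectivity rests on rates, since deprotonation of the hydroxyl and exchange at the iodide ortho to the triflate should be much faster at −78 °C than Grignard addition to the ester or to boron.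

**Step 9**
Reactants: 17 (S)-2-[3-(benzyloxy)-4,5-dimethoxyphenyl]-7-methoxy-8-(4,4,5,5-tetramethyl-1,3,2-dioxaborolan-2-yl)chroman-4-one
Product: 18 (S)-2-[3-(benzyloxy)-4,5-dimethoxyphenyl]-8-hydroxy-7-methoxychroman-4-one
Conditions: NaBO3·4H2O, THF/H2O (1:1), 0 °C → rt
Reagents that add atoms: sodium perborate, [Na+].[Na+].O[B-]1(O)OO[B-](O)(O)OO1
Why: Boronate oxidation: peroxide adds to boron and the aryl group migrates from boron to oxygen, so the hydroxyl appears exactly at C8; perborate is only mildly basic and the reaction is short and cold, which should leave C2 and the aryl ketone untouched.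

**Step 10**
Reactants: 18 (S)-2-[3-(benzyloxy)-4,5-dimethoxyphenyl]-8-hydroxy-7-methoxychroman-4-one
Product: 19 (S)-2-[3-(benzyloxy)-4,5-dimethoxyphenyl]-7,8-dimethoxychroman-4-one
Conditions: TMSCHN2, iPr2NEt, MeCN/MeOH (9:1), rt
Reagents that add atoms: trimethylsilyldiazomethane, C[Si](C)(C)C=[N+]=[N-]
Why: O-methylation of the only free phenol by a diazoalkane under nearly neutral conditions, which avoids the carbonate bases that open flavanones; the ring B oxygen is still benzylated, so only C8–OH reacts.

**Step 11**
Reactants: 19 (S)-2-[3-(benzyloxy)-4,5-dimethoxyphenyl]-7,8-dimethoxychroman-4-one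
Product: 20 (S)-2-(3-hydroxy-4,5-dimethoxyphenyl)-7,8-dimethoxychroman-4-one
Conditions: H2 (1 atm), Pd/C, EtOAc, rt
Reagents that add atoms: none
Why: Hydrogenolysis of the aryl benzyl ether under neutral conditions, in which C2 cannot epimerise; an aprotic solvent, ambient pressure and stopping at full conversion should spare the C2–O1 bond and the ketone.

## Compound list

1 | 2-iodo-5-methoxyphenol | COc1ccc(I)c(O)c1 | starting material
2 | 2-iodo-5-methoxyphenyl N,N-diethylcarbamate | CCN(CC)C(=O)Oc1cc(OC)ccc1I | intermediate
3 | lithium [2-(diethylcarbamoyloxy)-3-iodo-6-methoxyphenyl]tri(propan-2-yloxy)borate | CCN(CC)C(=O)Oc1c(I)ccc(OC)c1[B-](OC(C)C)(OC(C)C)OC(C)C.[Li+] | intermediate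
4 | 6-iodo-3-methoxy-2-(4,4,5,5-tetramethyl-1,3,2-dioxaborolan-2-yl)phenyl N,N-diethylcarbamate | CCN(CC)C(=O)Oc1c(I)ccc(OC)c1B1OC(C)(C)C(C)(C)O1 | intermediate
5 | 6-iodo-3-methoxy-2-(4,4,5,5-tetramethyl-1,3,2-dioxaborolan-2-yl)phenol | COc1ccc(I)c(O)c1B1OC(C)(C)C(C)(C)O1 | intermediate
6 | 6-iodo-3-methoxy-2-(4,4,5,5-tetramethyl-1,3,2-dioxaborolan-2-yl)phenyl trifluoromethanesulfonate | COc1ccc(I)c(OS(=O)(=O)C(F)(F)F)c1B1OC(C)(C)C(C)(C)O1 | intermediate
7 | 3-hydroxy-4,5-dimethoxybenzoic acid | COc1cc(C(=O)O)cc(O)c1OC | starting material
8 | benzyl 3-(benzyloxy)-4,5-dimethoxybenzoate | COc1cc(C(=O)OCc2ccccc2)cc(OCc2ccccc2)c1OC | intermediate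
9 | 3-(benzyloxy)-4,5-dimethoxybenzoic acid | COc1cc(C(=O)O)cc(OCc2ccccc2)c1OC | intermediate
10 | potassium monomethyl malonate (potassium 3-methoxy-3-oxopropanoate) | COC(=O)CC(=O)[O-].[K+] | starting material
11 | [3-(benzyloxy)-4,5-dimethoxyphenyl](1H-imidazol-1-yl)methanone | COc1cc(C(=O)n2ccnc2)cc(OCc2ccccc2)c1OC | intermediate
12 | methyl 3-[3-(benzyloxy)-4,5-dimethoxyphenyl]-3-oxopropanoate | COC(=O)CC(=O)c1cc(OC)c(OC)c(OCc2ccccc2)c1 | intermediate
13 | methyl (S)-3-[3-(benzyloxy)-4,5-dimethoxyphenyl]-3-hydroxypropanoate | COC(=O)C[C@H](O)c1cc(OC)c(OC)c(OCc2ccccc2)c1 | intermediate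
14 | chloromagnesium (S)-1-[3-(benzyloxy)-4,5-dimethoxyphenyl]-3-methoxy-3-oxopropan-1-olate | COC(=O)C[C@H](O[Mg]Cl)c1cc(OC)c(OC)c(OCc2ccccc2)c1 | intermediate
15 | 1-methoxy-2-(4,4,5,5-tetramethyl-1,3,2-dioxaborolan-2-yl)-3,4-didehydrobenzene (3-boryl-4-methoxybenzyne) | COC1=C(B2OC(C)(C)C(C)(C)O2)C#CC=C1 | intermediate
16 | chloro{2-[(S)-1-(3-benzyloxy-4,5-dimethoxyphenyl)-3-methoxy-3-oxopropoxy]-4-methoxy-3-(4,4,5,5-tetramethyl-1,3,2-dioxaborolan-2-yl)phenyl}magnesium | COC(=O)C[C@H](Oc1c([Mg]Cl)ccc(OC)c1B1OC(C)(C)C(C)(C)O1)c1cc(OC)c(OC)c(OCc2ccccc2)c1 | intermediate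
17 | (S)-2-[3-(benzyloxy)-4,5-dimethoxyphenyl]-7-methoxy-8-(4,4,5,5-tetramethyl-1,3,2-dioxaborolan-2-yl)chroman-4-one | COc1cc([C@@H]2CC(=O)c3ccc(OC)c(B4OC(C)(C)C(C)(C)O4)c3O2)cc(OCc2ccccc2)c1OC | intermediate
18 | (S)-2-[3-(benzyloxy)-4,5-dimethoxyphenyl]-8-hydroxy-7-methoxychroman-4-one | COc1cc([C@@H]2CC(=O)c3ccc(OC)c(O)c3O2)cc(OCc2ccccc2)c1OC | intermediate
19 | (S)-2-[3-(benzyloxy)-4,5-dimethoxyphenyl]-7,8-dimethoxychroman-4-one | COc1cc([C@@H]2CC(=O)c3ccc(OC)c(OC)c3O2)cc(OCc2ccccc2)c1OC | intermediate
20 | (S)-2-(3-hydroxy-4,5-dimethoxyphenyl)-7,8-dimethoxychroman-4-one | COc1cc([C@@H]2CC(=O)c3ccc(OC)c(OC)c3O2)cc(O)c1OC | target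

## Step count and least certain steps

Total step count: 11. Longest linear sequence: 8 (steps 1–4, then 8–11); the ring B branch (steps 5–7) joins at step 8.

**Step 8 (key step, Proposed new method).** What may go wrong: the aggregated magnesium alkoxide may be too weak a nucleophile, so that the aryne is consumed by carbomagnesiation or oligomerisation. The bulk of a secondary benzylic alkoxide next to the boronate may override the boryl effect and reverse the regiochemistry. Retro-aldol fragmentation of the alkoxide, ring opening and re-closure at C2 after cyclisation, and Grignard attack at boron are further risks. Fallback (known chemistry), setting out from keto ester 12 and coming back to the route at 19: hydrogenation of 12 with the enantiomeric catalyst RuCl2[(S)-BINAP] would give methyl (R)-3-[3-(benzyloxy)-4,5-dimethoxyphenyl]-3-hydroxypropanoate F1. Aminolysis with MeNH(OMe)·HCl and iPrMgCl would give the Weinreb amide (R)-3-[3-(benzyloxy)-4,5-dimethoxyphenyl]-3-hydroxy-N-methoxy-N-methylpropanamide F2. Ortho-lithiation of 1,2-dimethoxy-3-(methoxymethoxy)benzene with n-BuLi next to the acetal oxygen gives [3,4-dimethoxy-2-(methoxymethoxy)phenyl]lithium F3, which in excess adds to F2 to give (R)-3-[3-(benzyloxy)-4,5-dimethoxyphenyl]-3-hydroxy-1-[3,4-dimethoxy-2-(methoxymethoxy)phenyl]propan-1-one F4. Mild acid methanolysis of the acetal frees the phenol, giving (R)-3-[3-(benzyloxy)-4,5-dimethoxyphenyl]-3-hydroxy-1-(2-hydroxy-3,4-dimethoxyphenyl)propan-1-one F5. An intramolecular Mitsunobu reaction (PPh3, DIAD, THF, 0 °C) then forms O1–C2 by SN2 displacement with inversion, turning the R carbinol into S at C2 and giving 19 directly, so steps 9 and 10 are not needed.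

**Step 2.** What may go wrong: exchange or migration of iodine under LiN(iPr)2, anionic Fries rearrangement if borate capture is slow, or loss of boron during the pinacol exchange. Fallback, setting out from 1 and coming back at 5 (bypassing 2–4): dehydrogenative O-silylation of 1 with Et2SiH2 ([Ir(cod)Cl]2 cat.) would give diethyl(2-iodo-5-methoxyphenoxy)silane F6. The Si–H group then directs iridium-catalysed C–H borylation with B2pin2 ([Ir(cod)Cl]2, 4,4′-di-tert-butyl-2,2′-bipyridine, THF, 80 °C) to the only free ortho position, giving diethyl[6-iodo-3-methoxy-2-(4,4,5,5-tetramethyl-1,3,2-dioxaborolan-2-yl)phenoxy]silane F7. Hydrolysis of the Si–O bond on work-up gives 5.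

**Step 3.** What may go wrong: incomplete reduction of a carbamate shielded on both sides, or loss of boron by protodeboronation or exchange with zirconium during reaction and work-up. Fallback, setting out from 1 and coming back at 5, changing the directing group so that release is an acetal cleavage: MOMCl/iPr2NEt gives 1-iodo-4-methoxy-2-(methoxymethoxy)benzene F8. Deprotonation between the two oxygens with lithium 2,2,6,6-tetramethylpiperidide in the presence of B(OiPr)3, then pinacol exchange, gives 2-[3-iodo-6-methoxy-2-(methoxymethoxy)phenyl]-4,4,5,5-tetramethyl-1,3,2-dioxaborolane F9. HCl in MeOH at room temperature removes the acetal and gives 5.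

**Step 7.** What may go wrong: incomplete enantioselection with an electron-rich aryl ketone, which would carry through to 20 unchanged. Fallback, setting out from 12 and coming back at 13: NaBH4 reduction gives racemic methyl 3-[3-(benzyloxy)-4,5-dimethoxyphenyl]-3-hydroxypropanoate F10. Lipase-catalysed acylation with vinyl acetate (Burkholderia cepacia lipase) is expected, by the usual size rule for secondary alcohols, to acetylate the R enantiomer to methyl (R)-3-acetoxy-3-[3-(benzyloxy)-4,5-dimethoxyphenyl]propanoate F11 and to leave the S alcohol 13, which is separated and enters step 8.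

**Step 11.** What may go wrong: over-reduction, that is hydrogenolysis of the benzylic C2–O1 bond or reduction of the C4 carbonyl. Fallback, setting out from 19 and arriving directly at 20: Lewis-acid debenzylation with BCl3 and pentamethylbenzene as cation scavenger in CH2Cl2 at −78 °C; no new compound is made.

## Further compounds

F1 | step 8 | methyl (R)-3-[3-(benzyloxy)-4,5-dimethoxyphenyl]-3-hydroxypropanoate | COC(=O)C[C@@H](O)c1cc(OC)c(OC)c(OCc2ccccc2)c1
F2 | step 8 | (R)-3-[3-(benzyloxy)-4,5-dimethoxyphenyl]-3-hydroxy-N-methoxy-N-methylpropanamide | CON(C)C(=O)C[C@@H](O)c1cc(OC)c(OC)c(OCc2ccccc2)c1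
F3 | step 8 | [3,4-dimethoxy-2-(methoxymethoxy)phenyl]lithium | COCOc1c([Li])ccc(OC)c1OC
F4 | step 8 | (R)-3-[3-(benzyloxy)-4,5-dimethoxyphenyl]-3-hydroxy-1-[3,4-dimethoxy-2-(methoxymethoxy)phenyl]propan-1-one | COCOc1c(C(=O)C[C@@H](O)c2cc(OC)c(OC)c(OCc3ccccc3)c2)ccc(OC)c1OC
F5 | step 8 | (R)-3-[3-(benzyloxy)-4,5-dimethoxyphenyl]-3-hydroxy-1-(2-hydroxy-3,4-dimethoxyphenyl)propan-1-one | COc1ccc(C(=O)C[C@@H](O)c2cc(OC)c(OC)c(OCc3ccccc3)c2)c(O)c1OC
F6 | step 2 | diethyl(2-iodo-5-methoxyphenoxy)silane | CC[SiH](CC)Oc1cc(OC)ccc1I
F7 | step 2 | diethyl[6-iodo-3-methoxy-2-(4,4,5,5-tetramethyl-1,3,2-dioxaborolan-2-yl)phenoxy]silane | CC[SiH](CC)Oc1c(I)ccc(OC)c1B1OC(C)(C)C(C)(C)O1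
F8 | step 3 | 1-iodo-4-methoxy-2-(methoxymethoxy)benzene | COCOc1cc(OC)ccc1I
F9 | step 3 | 2-[3-iodo-6-methoxy-2-(methoxymethoxy)phenyl]-4,4,5,5-tetramethyl-1,3,2-dioxaborolane | COCOc1c(I)ccc(OC)c1B1OC(C)(C)C(C)(C)O1
F10 | step 7 | methyl (RS)-3-[3-(benzyloxy)-4,5-dimethoxyphenyl]-3-hydroxypropanoate | COC(=O)CC(O)c1cc(OC)c(OC)c(OCc2ccccc2)c1
F11 | step 7 | methyl (R)-3-acetoxy-3-[3-(benzyloxy)-4,5-dimethoxyphenyl]propanoate | COC(=O)C[C@@H](OC(C)=O)c1cc(OC)c(OC)c(OCc2ccccc2)c1
F0 | step 11 | none | none
A1 | alternative 1 | 6-iodo-2,3-dimethoxyphenol | COc1ccc(I)c(O)c1OC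
A2 | alternative 1 | 1-(benzyloxy)-5-ethynyl-2,3-dimethoxybenzene | C#Cc1cc(OC)c(OC)c(OCc2ccccc2)c1
A3 | alternative 1 | 2-[3-(benzyloxy)-4,5-dimethoxyphenyl]-7,8-dimethoxy-4H-chromen-4-one | COc1cc(-c2cc(=O)c3ccc(OC)c(OC)c3o2)cc(OCc2ccccc2)c1OC
A4 | alternative 2 | trimethyl({2-[1-(trimethylsilyloxy)ethenyl]-5,6-dimethoxycyclohexa-1,5-dien-1-yl}oxy)silane | C=C(O[Si](C)(C)C)C1=C(O[Si](C)(C)C)C(OC)=C(OC)CC1
A5 | alternative 2 | 3-(benzyloxy)-4,5-dimethoxybenzaldehyde | COc1cc(C=O)cc(OCc2ccccc2)c1OC
A6 | alternative 2 | (S)-2-[3-(benzyloxy)-4,5-dimethoxyphenyl]-7,8-dimethoxy-2,3,5,6-tetrahydro-4H-chromen-4-one | COC1=C(OC)C2=C(CC1)C(=O)C[C@@H](c1cc(OC)c(OC)c(OCc3ccccc3)c1)O2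
A7 | alternative 3 | (1S,3S)-1-(2-bromo-3,4-dimethoxyphenyl)-3-[3-(benzyloxy)-4,5-dimethoxyphenyl]propane-1,3-diol | COc1cc([C@@H](O)C[C@H](O)c2ccc(OC)c(OC)c2Br)cc(OCc2ccccc2)c1OC
A8 | alternative 3 | (2S,4S)-2-[3-(benzyloxy)-4,5-dimethoxyphenyl]-7,8-dimethoxychroman-4-ol | COc1cc([C@@H]2C[C@H](O)c3ccc(OC)c(OC)c3O2)cc(OCc2ccccc2)c1OC
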